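**Strategy**

The plan rests on opening ring C at O1–C8a, C4–C4a and O1–C2, which reduces the flavonol core to a ring A aryne (C4a≡C8a) and a 3-arylpropiolic acid. The feature exploited is the C5 oxygen of ring A, which sits beside C4a and polarizes the aryne so that the carboxylate oxygen bonds to C8a and the acyl carbon migrates to C4a; the phenoxide then closes ring C at C2. One fluoride-triggered operation thus joins an ortho-silylaryl triflate, 3,5-bis(methoxymethoxy)-2-(trimethylsilyl)phenyl triflate, with the acid to give protected apigenin. C3 hydroxylation, C8 iodination and Negishi attachment of the resolved lavandulyl unit follow, so that no ene-active side chain is present when the aryne is formed.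

Key step: step 7

Remark (assumption): porcine pancreatic lipase is taken to acylate (S)-lavandulol faster than (R)-lavandulol, so the unreacted alcohol is the (R)-enantiomer; this alcohol has the spatial arrangement of the target, whose side-chain descriptor is S only because CH2–aryl ranks below isopropenyl.

**Route**

Step 1
Reactants: 1 phloroglucinol
Product: 2 3,5-bis(methoxymethoxy)phenol
Conditions: MOMCl (2.1 equiv), i-Pr2NEt, DMF, 0 °C to rt; chromatography
Reagents that add atoms: chloromethyl methyl ether (MOMCl), COCCl
Why: Statistical Williamson-type O-alkylation of the symmetrical triphenol with two equivalents of MOMCl should give the bis-ether as the main fraction, separable from the mono-ether (recyclable) and the tris-ether.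

Step 2
Reactants: 2 3,5-bis(methoxymethoxy)phenol
Product: 3 3,5-bis(methoxymethoxy)phenyl N-isopropylcarbamate
Conditions: i-PrNCO (1.2 equiv), Et3N (cat.), CH2Cl2, rt
Reagents that add atoms: isopropyl isocyanate, CC(C)N=C=O
Why: Base-catalysed addition of the phenol to the isocyanate (carbamoylation) installs a strong ortho-directing group that, unlike an N,N-dialkyl carbamate, can later be removed under mild E1cB conditions.

Step 3
Reactants: 3 3,5-bis(methoxymethoxy)phenyl N-isopropylcarbamate
Product: 7 3,5-bis(methoxymethoxy)-2-(trimethylsilyl)phenyl N-isopropylcarbamate, via N-TBS carbamate 4 (not isolated), via C2 aryllithium 5 (not isolated), via N-TBS C2-TMS carbamate 6 (not isolated)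
Conditions: TBSOTf (1.05 equiv), TMEDA, Et2O, 0 °C to rt; n-BuLi (1.2 equiv), TMEDA, −78 °C; TMSCl, −78 °C to rt; brief cold aq. NaHSO4 work-up
Reagents that add atoms: chlorotrimethylsilane (TMSCl), C[Si](C)(C)Cl
Why: Directed ortho-metalation: once the N–H is masked in situ as the N-silyl carbamate (which prevents loss of isopropyl isocyanate), n-BuLi/TMEDA should lithiate C2, the site flanked by the carbamate and a MOM ether, in preference to C4 between the two weaker MOM directors, and TMSCl quenches the aryllithium before the N–Si bond is hydrolysed on work-up.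

Step 4
Reactants: 7 3,5-bis(methoxymethoxy)-2-(trimethylsilyl)phenyl N-isopropylcarbamate
Product: 9 3,5-bis(methoxymethoxy)-2-(trimethylsilyl)phenyl trifluoromethanesulfonate, via 2-silylphenol 8 (not isolated)
Conditions: DBU, Et2NH, MeCN, 40–60 °C; then PhNTf2, rt
Reagents that add atoms: N-phenylbis(trifluoromethanesulfonimide) (PhNTf2), O=S(=O)(N(c1ccccc1)S(=O)(=O)C(F)(F)F)C(F)(F)F
Why: Base-induced E1cB cleavage of the N-monosubstituted carbamate (the isopropyl isocyanate is scavenged by Et2NH as a urea) frees the phenoxide, which is O-sulfonylated in the same flask by PhNTf2, a triflating agent mild enough for the MOM ethers and the aryl–silicon bond.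

Step 5
Reactants: 10 4-iodophenol
Product: 11 1-iodo-4-(methoxymethoxy)benzene
Conditions: MOMCl, i-Pr2NEt, CH2Cl2, 0 °C to rt
Reagents that add atoms: chloromethyl methyl ether (MOMCl), COCCl
Why: Williamson-type O-alkylation of the phenol with MOMCl under amine base masks the only acidic, aryne-reactive OH of this fragment and leaves the aryl iodide untouched.

Step 6
Reactants: 11 1-iodo-4-(methoxymethoxy)benzene; 12 propiolic acid
Product: 13 3-[4-(methoxymethoxy)phenyl]prop-2-ynoic acid
Conditions: PdCl2(PPh3)2 (5 mol%), 1,4-bis(diphenylphosphino)butane (10 mol%), DBU (2.2 equiv), DMSO, rt; cold aq. NaHSO4 to pH 3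
Reagents that add atoms: none
Why: Copper-free Sonogashira coupling of the aryl iodide with propiolic acid at ambient temperature should give the arylpropiolic acid directly, the absence of copper and heat suppressing decarboxylation.

Step 7
Reactants: 9 3,5-bis(methoxymethoxy)-2-(trimethylsilyl)phenyl trifluoromethanesulfonate; 13 3-[4-(methoxymethoxy)phenyl]prop-2-ynoic acid
Product: 16 5,7-bis(methoxymethoxy)-2-[4-(methoxymethoxy)phenyl]chromen-4-one, via aryne 14 (not isolated), via ortho-acyl phenoxide ynone 15 (not isolated)
Conditions: 9 (1.5 equiv), CsF (4 equiv), THF, sealed tube, 125 °C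
Reagents that add atoms: none
Why: Fluoride removes the trimethylsilyl group and expels triflate to give aryne 14, whose carbon C8a (remote from the C5 oxygen) is attacked by the carboxylate oxygen of 13; the aryl anion left at C4a, stabilized inductively by the adjacent 5-OMOM group, adds to the ester carbonyl and the four-membered adduct opens to the ortho-acyl phenoxide 15, so that O1–C8a and C4–C4a are formed by net insertion into the acid C–O bond. The closest known reaction type is the fluoride-mediated C–O insertion of arynes into carboxylic acids giving ortho-hydroxyaryl ketones, which with arylpropiolic acids continues to flavones. Ring C is then closed by 6-endo-dig oxa-Michael addition of the phenoxide oxygen to the alkyne carbon that becomes C2 (O1–C2), and protonation at C3 should give 16. No stereocenter is formed. The step needs oxygen delivery to C8a and not to C4a, which the inductive and steric bias of the 5-OMOM group on the distorted aryne should secure, and it needs 6-endo over 5-exo closure, which the polarization of the ynone (electrophilic β-carbon, no π-acidic metal present) should secure.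

Step 8
Reactants: 16 5,7-bis(methoxymethoxy)-2-[4-(methoxymethoxy)phenyl]chromen-4-one
Product: 19 3-hydroxy-5,7-bis(methoxymethoxy)-2-[4-(methoxymethoxy)phenyl]chromen-4-one, via 3-lithioflavone 17 (not isolated), via flavon-3-yl dimethyl boronate 18 (not isolated)
Conditions: LiN(i-Pr)2 (LDA, 1.3 equiv), THF, −78 °C; B(OMe)3, −78 to 0 °C; AcOH, 30% H2O2, 0 °C to rt
Reagents that add atoms: hydrogen peroxide, OO
Why: The C3–H next to the C4 carbonyl is the most acidic C–H and should be removed by LDA at −78 °C (C3 lithiation of flavones), the vinyllithium is trapped as the boronate, and peroxide oxidation of the C–B bond (boronate oxidation with 1,2-migration) should give the flavonol without touching the MOM ethers.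

Step 9
Reactants: 19 3-hydroxy-5,7-bis(methoxymethoxy)-2-[4-(methoxymethoxy)phenyl]chromen-4-one
Product: 20 3,5,7-tris(methoxymethoxy)-2-[4-(methoxymethoxy)phenyl]chromen-4-one
Conditions: MOMCl, i-Pr2NEt, CH2Cl2, 0 to 40 °C
Reagents that add atoms: chloromethyl methyl ether (MOMCl), COCCl
Why: Williamson-type O-alkylation of the acidic enolic 3-OH masks it against oxidation by NIS in step 10 and against protonolysis of the organozinc reagent in step 13.

Step 10
Reactants: 20 3,5,7-tris(methoxymethoxy)-2-[4-(methoxymethoxy)phenyl]chromen-4-one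
Product: 21 8-iodo-3,5,7-tris(methoxymethoxy)-2-[4-(methoxymethoxy)phenyl]chromen-4-one
Conditions: NIS (1.05 equiv), DMF, 0 °C to rt, dark
Reagents that add atoms: N-iodosuccinimide (NIS), O=C1CCC(=O)N1I
Why: Electrophilic aromatic iodination should occur on the phloroglucinol-type ring A at C8, because with the 5-oxygen alkylated C8 is para to it and flanked by only one MOM ether whereas C6 lies between two, and ring B is deactivated by conjugation with the pyranone.

Step 11
Reactants: 22 racemic lavandulol
Product: 23 (R)-lavandulol, (2R)-5-methyl-2-(prop-1-en-2-yl)hex-4-en-1-ol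
Conditions: porcine pancreatic lipase, succinic anhydride (0.7 equiv), Et2O, rt, run past half conversion; aq. Na2CO3 extraction; second pass if needed
Reagents that add atoms: none
Why: Lipase-catalysed kinetic resolution by acylation should convert the (S)-alcohol into its acidic hemisuccinate, which is washed out with aqueous carbonate, leaving the (R)-alcohol whose stereocenter becomes that of the target.

Step 12
Reactants: 23 (R)-lavandulol
Product: 24 (R)-lavandulyl iodide, (3R)-3-(iodomethyl)-2,6-dimethylhepta-1,5-diene
Conditions: I2, PPh3, imidazole, CH2Cl2, 0 °C to rt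
Reagents that add atoms: iodine, II
Why: Appel-type iodination proceeds by SN2 displacement at the primary CH2 only, so the adjacent stereocenter and both alkenes should be unaffected.

Step 13
Reactants: 24 (R)-lavandulyl iodide; 21 8-iodo-3,5,7-tris(methoxymethoxy)-2-[4-(methoxymethoxy)phenyl]chromen-4-one
Product: 26 3,5,7-tris(methoxymethoxy)-2-[4-(methoxymethoxy)phenyl]-8-[(2S)-5-methyl-2-(prop-1-en-2-yl)hex-4-en-1-yl]chromen-4-one, via (R)-lavandulylzinc iodide 25 (not isolated)
Conditions: 24 (2 equiv), Zn dust (activated with BrCH2CH2Br/TMSCl), LiCl, THF, 25–40 °C; then 21, Pd(OAc)2 (5 mol%), SPhos (10 mol%), THF, rt to 50 °C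
Reagents that add atoms: none
Why: LiCl-assisted zinc insertion into the primary C–I bond gives a configurationally secure alkylzinc iodide (the stereocenter is one carbon away from zinc), and Negishi cross-coupling with the aryl iodide under a bulky biarylphosphine should favour reductive elimination at the di-ortho-substituted C8 over β-hydride elimination while tolerating the C4 carbonyl and the MOM ethers.

Step 14
Reactants: 26 3,5,7-tris(methoxymethoxy)-2-[4-(methoxymethoxy)phenyl]-8-[(2S)-5-methyl-2-(prop-1-en-2-yl)hex-4-en-1-yl]chromen-4-one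
Product: 27 3,5,7-trihydroxy-2-(4-hydroxyphenyl)-8-[(2S)-5-methyl-2-(prop-1-en-2-yl)hex-4-en-1-yl]chromen-4-one (CNP0185677.2)
Conditions: dilute HCl (about 0.5 M, from conc. aq. HCl) in MeOH, rt to 40 °C, monitored; NaHCO3 quench
Reagents that add atoms: none
Why: Acid-catalysed acetal exchange with methanol (methanolysis of the four MOM ethers to dimethoxymethane) under dilute, low-temperature conditions should free the four hydroxyl groups while both alkenes and the allylic stereocenter are preserved.

**Compound list**

1 | phloroglucinol (benzene-1,3,5-triol) | Oc1cc(O)cc(O)c1 | starting material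
2 | 3,5-bis(methoxymethoxy)phenol | COCOc1cc(O)cc(OCOC)c1 | intermediate
3 | 3,5-bis(methoxymethoxy)phenyl N-isopropylcarbamate | CC(C)NC(=O)Oc1cc(OCOC)cc(OCOC)c1 | intermediate
4 | 3,5-bis(methoxymethoxy)phenyl N-(tert-butyldimethylsilyl)-N-isopropylcarbamate | CC(C)N(C(=O)Oc1cc(OCOC)cc(OCOC)c1)[Si](C)(C)C(C)(C)C | intermediate (not isolated)
5 | 2-lithio-3,5-bis(methoxymethoxy)phenyl N-(tert-butyldimethylsilyl)-N-isopropylcarbamate | CC(C)N(C(=O)Oc1cc(OCOC)cc(OCOC)c1[Li])[Si](C)(C)C(C)(C)C | intermediate (not isolated)
6 | 3,5-bis(methoxymethoxy)-2-(trimethylsilyl)phenyl N-(tert-butyldimethylsilyl)-N-isopropylcarbamate | CC(C)N(C(=O)Oc1cc(OCOC)cc(OCOC)c1[Si](C)(C)C)[Si](C)(C)C(C)(C)C | intermediate (not isolated)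
7 | 3,5-bis(methoxymethoxy)-2-(trimethylsilyl)phenyl N-isopropylcarbamate | CC(C)NC(=O)Oc1cc(OCOC)cc(OCOC)c1[Si](C)(C)C | intermediate
8 | 3,5-bis(methoxymethoxy)-2-(trimethylsilyl)phenol (formed as its amidinium phenoxide) | COCOc1cc(O)c([Si](C)(C)C)c(OCOC)c1 | intermediate (not isolated)
9 | 3,5-bis(methoxymethoxy)-2-(trimethylsilyl)phenyl trifluoromethanesulfonate | COCOc1cc(OCOC)c([Si](C)(C)C)c(OS(=O)(=O)C(F)(F)F)c1 | intermediate (aryne precursor of the key step)
10 | 4-iodophenol | Oc1ccc(I)cc1 | starting material
11 | 1-iodo-4-(methoxymethoxy)benzene | COCOc1ccc(I)cc1 | intermediate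
12 | propiolic acid (prop-2-ynoic acid) | C#CC(=O)O | starting material
13 | 3-[4-(methoxymethoxy)phenyl]prop-2-ynoic acid | COCOc1ccc(cc1)C#CC(=O)O | intermediate (acid partner of the key step)
14 | 3,5-bis(methoxymethoxy)benzyne (1,2-didehydro-3,5-bis(methoxymethoxy)benzene) | COCOC1=CC(OCOC)=CC#C1 | intermediate (not isolated)
15 | caesium 2-{3-[4-(methoxymethoxy)phenyl]prop-2-ynoyl}-3,5-bis(methoxymethoxy)phenolate | [Cs+].[O-]c1cc(OCOC)cc(OCOC)c1C(=O)C#Cc1ccc(OCOC)cc1 | intermediate (not isolated)
16 | 5,7-bis(methoxymethoxy)-2-[4-(methoxymethoxy)phenyl]chromen-4-one | COCOc1ccc(cc1)-c1cc(=O)c2c(OCOC)cc(OCOC)cc2o1 | intermediate (product of the key step)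
17 | 3-lithio-5,7-bis(methoxymethoxy)-2-[4-(methoxymethoxy)phenyl]chromen-4-one | COCOc1ccc(cc1)-c1oc2cc(OCOC)cc(OCOC)c2c(=O)c1[Li] | intermediate (not isolated)
18 | dimethyl {5,7-bis(methoxymethoxy)-2-[4-(methoxymethoxy)phenyl]-4-oxochromen-3-yl}boronate | COCOc1ccc(cc1)-c1oc2cc(OCOC)cc(OCOC)c2c(=O)c1B(OC)OC | intermediate (not isolated)
19 | 3-hydroxy-5,7-bis(methoxymethoxy)-2-[4-(methoxymethoxy)phenyl]chromen-4-one | COCOc1ccc(cc1)-c1oc2cc(OCOC)cc(OCOC)c2c(=O)c1O | intermediate
20 | 3,5,7-tris(methoxymethoxy)-2-[4-(methoxymethoxy)phenyl]chromen-4-one | COCOc1ccc(cc1)-c1oc2cc(OCOC)cc(OCOC)c2c(=O)c1OCOC | intermediate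
21 | 8-iodo-3,5,7-tris(methoxymethoxy)-2-[4-(methoxymethoxy)phenyl]chromen-4-one | COCOc1ccc(cc1)-c1oc2c(I)c(OCOC)cc(OCOC)c2c(=O)c1OCOC | intermediate
22 | racemic lavandulol, 5-methyl-2-(prop-1-en-2-yl)hex-4-en-1-ol | C=C(C)C(CC=C(C)C)CO | starting material
23 | (R)-lavandulol, (2R)-5-methyl-2-(prop-1-en-2-yl)hex-4-en-1-ol | C=C(C)[C@@H](CC=C(C)C)CO | intermediate
24 | (R)-lavandulyl iodide, (3R)-3-(iodomethyl)-2,6-dimethylhepta-1,5-diene | C=C(C)[C@@H](CC=C(C)C)CI | intermediate
25 | (R)-lavandulylzinc iodide, [(2R)-5-methyl-2-(prop-1-en-2-yl)hex-4-en-1-yl]zinc iodide (RZnI) | C=C(C)[C@@H](CC=C(C)C)C[Zn]I | intermediate (not isolated)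
26 | 3,5,7-tris(methoxymethoxy)-2-[4-(methoxymethoxy)phenyl]-8-[(2S)-5-methyl-2-(prop-1-en-2-yl)hex-4-en-1-yl]chromen-4-one | C=C(C)[C@@H](CC=C(C)C)Cc1c(OCOC)cc(OCOC)c2c(=O)c(OCOC)c(-c3ccc(OCOC)cc3)oc12 | intermediate
27 | 3,5,7-trihydroxy-2-(4-hydroxyphenyl)-8-[(2S)-5-methyl-2-(prop-1-en-2-yl)hex-4-en-1-yl]chromen-4-one (8-lavandulylkaempferol, CNP0185677.2) | C=C(C)[C@@H](CC=C(C)C)Cc1c(O)cc(O)c2c(=O)c(O)c(-c3ccc(O)cc3)oc12 | target

**Step count and risk**

Total step count: 14 steps.
Longest linear sequence: 10 steps (steps 1, 2, 3, 4, 7, 8, 9, 10, 13, 14).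

Steps most likely to fail:

1. Step 7 (aryne–propiolic acid annulation). The C4a aryl anion may be protonated by the free acid before it reaches the carbonyl, which stops the sequence at plain O-arylation. The caesium arylpropiolate may also lose CO2 at 125 °C, or the anion may add to the alkyne terminus instead of the carbonyl. Fallback, setting out from 1 and returning at 16: ring C is built by a thermal phenol–β-ketoester cyclocondensation. Phloroglucinol 1 is heated neat with commercial ethyl 3-(4-hydroxyphenyl)-3-oxopropanoate (about 240 °C, microwave). Loss of ethanol, C-acylation of the symmetrical triphenol and cyclodehydration should give apigenin F1. Exhaustive protection (NaH, MOMCl, DMF, 0 °C to rt, the strong base being needed for the chelated 5-OH) then rejoins the route at 16.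

2. Step 13 (Negishi coupling at C8). Transmetalation and reductive elimination at the di-ortho-substituted C8 may be slow enough for β-hydride elimination from the alkylpalladium intermediate (giving a diene and the reduced arene) or homocoupling to take over. Incomplete or scrambling zinc insertion is a lesser concern. Fallback, setting out from 24 and returning at 26: the nucleophile is changed from zinc to boron and generated without zinc metal. Lithium–iodine exchange on 24 (t-BuLi, 2 equiv, Et2O, −78 °C) followed by B-methoxy-9-borabicyclo[3.3.1]nonane should give lithium B-methoxy-B-[(R)-lavandulyl]-9-borabicyclo[3.3.1]nonan-9-uide F2. This is used directly in a B-alkyl Suzuki–Miyaura coupling with 21 (PdCl2(dppf), AsPh3, aq. K3PO4, DMF, rt to 45 °C), the wide-bite-angle ligand favouring reductive elimination, to give 26.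

3. Step 14 (global MOM removal). The Brønsted acid needed for acetal cleavage may protonate the isopropenyl or prenyl alkene. The cation could then be captured by the neighbouring 7-OH (chroman formation), by methanol or by chloride, or the alkene could migrate into the position of the stereocenter. Fallback, setting out from 26 and returning at 27: deprotection by trans-silylation without free acid. TMSOTf with 2,2'-bipyridyl (CH2Cl2, 0 °C to rt) should convert each aryl and enol MOM ether into a trimethylsilyl ether, the methoxymethyl cation being taken up by the bipyridyl, to give the tetrakis(trimethylsilyl) ether F3. Stirring with water (or K2CO3 in MeOH) then hydrolyses the silyl ethers to 27.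

Further compounds
F1 | step 7 | apigenin, 5,7-dihydroxy-2-(4-hydroxyphenyl)chromen-4-one | O=c1cc(-c2ccc(O)cc2)oc2cc(O)cc(O)c12
F2 | step 13 | lithium B-methoxy-B-[(R)-lavandulyl]-9-borabicyclo[3.3.1]nonan-9-uide | [Li+].CO[B-]1(C[C@H](CC=C(C)C)C(C)=C)C2CCCC1CCC2
F3 | step 14 | 8-[(2S)-5-methyl-2-(prop-1-en-2-yl)hex-4-en-1-yl]-3,5,7-tris(trimethylsilyloxy)-2-[4-(trimethylsilyloxy)phenyl]chromen-4-one | C=C(C)[C@@H](CC=C(C)C)Cc1c(O[Si](C)(C)C)cc(O[Si](C)(C)C)c2c(=O)c(O[Si](C)(C)C)c(-c3ccc(O[Si](C)(C)C)cc3)oc12
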